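The depside is cut at the aryl ester between the ring A carbonyl and O4 of ring B, and ring B is then traced back to a non-aromatic cyclohexenone. Ring B carries its carboxyl on C1, oxygens on C2 and C4 and the pentyl chain on C6, exactly the substitution left behind when a malonate diester and a 4-alkylbut-3-en-2-one are stitched together. One operation therefore forges C1–C6 by conjugate addition and C2–C3 by ester condensation, closing the carbocycle with all four substituents already placed. Its precursors are simply (E)-non-3-en-2-one and dibenzyl malonate; the benzyl ester that survives is a masked acid, freed with hydrogen in the last step without harm to the aryl ester link.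

Key step: step 1

Remark:
- Ring B is numbered from its carboxyl-bearing carbon (C1), and the cyclohexenone uses the same numbers.
- The target has no stereocentre. The chiral ring B intermediates are racemic, and one enantiomer is drawn.
- Sodium, potassium or lithium salts that exist only until the acidic work-up are not numbered.

Step 1
Reactants: 1 (E)-non-3-en-2-one; 2 dibenzyl malonate
Product: 4 benzyl trans-2-hydroxy-4-oxo-6-pentylcyclohex-2-ene-1-carboxylate (racemic), via Michael adduct 3 (not isolated)
Conditions: NaOCH2Ph (1.1 equiv, 1 M in BnOH), THF, rt → 65 °C; sodium salt taken into water and washed with toluene; then aq. HCl, 0 °C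
Reagents that add atoms: none
Why: NaOCH2Ph deprotonates 2, and the soft, stabilised carbanion adds reversibly to the β-carbon (C4) of enone 1 to make the C1–C6 bond of ring B and give 3; proton exchange then brings up the terminal methyl-ketone enolate, which attacks one of the two equivalent benzyl ester carbonyls, makes the C2–C3 bond and expels benzyloxide. The closest known reaction type is the tandem Michael addition–Claisen (Dieckmann-type) condensation of dialkyl malonates with alk-3-en-2-ones, the standard entry to alkyl 6-alkyl-2,4-dioxocyclohexanecarboxylates. The single ring closes in the favoured 6-(enolendo)-exo-trig mode, whereas the internal enolate of the same ketone could only form a strained four-membered ring, so one constitution results. All events up to this point are equilibria, and they are drained by irreversible deprotonation of the product, a vinylogous acid, which is why a full equivalent of base is used. C6 is created without facial bias (racemate), and C1, an epimerisable β-keto ester carbon, settles under thermodynamic control trans to the pentyl group with both substituents pseudo-equatorial; both centres disappear in step 2, so no control is required. The step needs 1,4- over 1,2-addition, secured by the stabilised nucleophile under reversible conditions, and an unscrambled ester, secured by matching the alkoxide to the benzyl esters.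

Step 2
Reactants: 4 benzyl trans-2-hydroxy-4-oxo-6-pentylcyclohex-2-ene-1-carboxylate
Product: 6 benzyl 2,4-dihydroxy-6-pentylbenzoate, via C3 bromide 5 (not isolated)
Conditions: Br2 (1.0 equiv), DMF, 0 °C; then 65 °C
Reagents that add atoms: none
Why: Electrophilic bromination of the enol at C3 gives 5, which on warming relays its bromine under the HBr present and loses HBr (halogenation–dehydrohalogenation aromatization of a dihydroresorcylate), the gain of aromaticity driving tautomerisation to the resorcinol and erasing C1 and C6 as stereocentres, while one equivalent of Br2 and a moderate temperature should hold back nuclear bromination and bromide-induced loss of the benzyl ester.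

Step 3
Reactants: 7 methyl 2,4-dihydroxy-6-methylbenzoate (methyl orsellinate)
Product: 8 methyl 2-hydroxy-4-methoxy-6-methylbenzoate
Conditions: MeI (1.05 equiv), K2CO3 (1.1 equiv), acetone, reflux
Reagents that add atoms: iodomethane, CI
Why: Williamson ether synthesis in which the C2 hydroxyl is tied up in a hydrogen bond to the ester carbonyl and is less acidic, so one equivalent of MeI and a mild carbonate base should alkylate only the free C4 phenol.

Step 4
Reactants: 8 methyl 2-hydroxy-4-methoxy-6-methylbenzoate
Product: 9 methyl 2-(benzyloxy)-4-methoxy-6-methylbenzoate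
Conditions: BnBr (1.3 equiv), K2CO3, DMF, 60 °C
Reagents that add atoms: benzyl bromide, BrCc1ccccc1
Why: Williamson etherification under more forcing conditions (dipolar aprotic solvent, heat, excess halide) breaks the chelate and caps the remaining phenol as a benzyl ether that falls off in the last step.

Step 5
Reactants: 9 methyl 2-(benzyloxy)-4-methoxy-6-methylbenzoate; 10 1-bromohexane
Product: 12 methyl 2-(benzyloxy)-6-heptyl-4-methoxybenzoate, via benzylic lithium species 11 (not isolated)
Conditions: LiN(iPr)2 (LDA, commercial solution, 1.2 equiv), THF, −78 °C, slow addition of 9; then 10 (1.5 equiv), DMPU, −78 → 0 °C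
Reagents that add atoms: none
Why: Lateral (benzylic) lithiation of an ortho-toluate, in which the ester acidifies the ortho-methyl group and stabilises the anion as an extended dienolate that is alkylated by the primary bromide in an SN2 reaction, while adding 9 slowly to excess amide at −78 °C keeps ester and anion apart and limits self-condensation.

Step 6
Reactants: 12 methyl 2-(benzyloxy)-6-heptyl-4-methoxybenzoate
Product: 13 2-(benzyloxy)-6-heptyl-4-methoxybenzoic acid
Conditions: KOH (excess), DMSO–H2O, 90 °C; then cold aq. HCl
Reagents that add atoms: KOH (potassium hydroxide), [K+].[OH-]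
Why: Saponification (acyl–oxygen cleavage) of a di-ortho-substituted benzoate needs poorly solvated hydroxide in hot aqueous DMSO, both ethers are inert to base, and cold acidification avoids decarboxylation of the electron-rich acid.

Step 7
Reactants: 13 2-(benzyloxy)-6-heptyl-4-methoxybenzoic acid; 6 benzyl 2,4-dihydroxy-6-pentylbenzoate
Product: 15 benzyl 4-{[2-(benzyloxy)-6-heptyl-4-methoxybenzoyl]oxy}-2-hydroxy-6-pentylbenzoate, via acyl trifluoroacetate 14 (not isolated)
Conditions: (CF3CO)2O (3 equiv), toluene, 0 °C → rt
Reagents that add atoms: none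
Why: Mixed-anhydride esterification (the classical trifluoroacetic anhydride depside coupling), in which 14 ionises towards an acylium ion stabilised by its ortho and para alkoxy groups so that the two flanking substituents do not block acyl transfer, and only the free C4 hydroxyl of 6 reacts because the C2 hydroxyl is hydrogen-bonded to the benzyl ester and no base is present to release it.

Step 8
Reactants: 15 benzyl 4-{[2-(benzyloxy)-6-heptyl-4-methoxybenzoyl]oxy}-2-hydroxy-6-pentylbenzoate
Product: 16 benzyl 4-{[2-(benzyloxy)-6-heptyl-4-methoxybenzoyl]oxy}-2-methoxy-6-pentylbenzoate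
Conditions: MeI (excess), K2CO3 (anhydrous), acetone, reflux
Reagents that add atoms: iodomethane, CI
Why: Williamson methylation of the only free phenol left, with a non-nucleophilic anhydrous carbonate and a depside carbonyl shielded by its two ortho substituents, so that acyl cleavage or acyl transfer should not compete.

Step 9
Reactants: 16 benzyl 4-{[2-(benzyloxy)-6-heptyl-4-methoxybenzoyl]oxy}-2-methoxy-6-pentylbenzoate
Product: 17 4-[(2-heptyl-6-hydroxy-4-methoxybenzoyl)oxy]-2-methoxy-6-pentylbenzoic acid (CNP0341430.0)
Conditions: H2 (1 atm), 10% Pd/C, EtOAc, rt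
Reagents that add atoms: none
Why: Catalytic hydrogenolysis cleaves both benzylic C–O bonds (ester and aryl ether) under neutral conditions that leave the aryl ester link, the methyl ethers and the arenes untouched.

Compound list
1 | (E)-non-3-en-2-one | CCCCC/C=C/C(C)=O | starting material
2 | dibenzyl malonate | O=C(CC(=O)OCc1ccccc1)OCc1ccccc1 | starting material
3 | dibenzyl 2-(2-oxononan-4-yl)propanedioate (racemic, R enantiomer drawn) | CCCCC[C@H](CC(C)=O)C(C(=O)OCc1ccccc1)C(=O)OCc1ccccc1 | intermediate
4 | benzyl trans-2-hydroxy-4-oxo-6-pentylcyclohex-2-ene-1-carboxylate (racemic, 1S,6R enantiomer drawn) | CCCCC[C@@H]1CC(=O)C=C(O)[C@H]1C(=O)OCc1ccccc1 | intermediate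
5 | benzyl trans-3-bromo-2-hydroxy-4-oxo-6-pentylcyclohex-2-ene-1-carboxylate (racemic) | CCCCC[C@@H]1CC(=O)C(Br)=C(O)[C@H]1C(=O)OCc1ccccc1 | intermediate
6 | benzyl 2,4-dihydroxy-6-pentylbenzoate | CCCCCc1cc(O)cc(O)c1C(=O)OCc1ccccc1 | intermediate
7 | methyl 2,4-dihydroxy-6-methylbenzoate (methyl orsellinate) | COC(=O)c1c(C)cc(O)cc1O | starting material
8 | methyl 2-hydroxy-4-methoxy-6-methylbenzoate | COC(=O)c1c(C)cc(OC)cc1O | intermediate
9 | methyl 2-(benzyloxy)-4-methoxy-6-methylbenzoate | COC(=O)c1c(C)cc(OC)cc1OCc1ccccc1 | intermediate
10 | 1-bromohexane | CCCCCCBr | starting material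
11 | methyl 2-(benzyloxy)-6-(lithiomethyl)-4-methoxybenzoate | [Li]Cc1cc(OC)cc(OCc2ccccc2)c1C(=O)OC | intermediate
12 | methyl 2-(benzyloxy)-6-heptyl-4-methoxybenzoate | CCCCCCCc1cc(OC)cc(OCc2ccccc2)c1C(=O)OC | intermediate
13 | 2-(benzyloxy)-6-heptyl-4-methoxybenzoic acid | CCCCCCCc1cc(OC)cc(OCc2ccccc2)c1C(=O)O | intermediate
14 | 2-(benzyloxy)-6-heptyl-4-methoxybenzoic trifluoroacetic anhydride | CCCCCCCc1cc(OC)cc(OCc2ccccc2)c1C(=O)OC(=O)C(F)(F)F | intermediate
15 | benzyl 4-{[2-(benzyloxy)-6-heptyl-4-methoxybenzoyl]oxy}-2-hydroxy-6-pentylbenzoate | CCCCCCCc1cc(OC)cc(OCc2ccccc2)c1C(=O)Oc1cc(O)c(C(=O)OCc2ccccc2)c(CCCCC)c1 | intermediate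
16 | benzyl 4-{[2-(benzyloxy)-6-heptyl-4-methoxybenzoyl]oxy}-2-methoxy-6-pentylbenzoate | CCCCCCCc1cc(OC)cc(OCc2ccccc2)c1C(=O)Oc1cc(OC)c(C(=O)OCc2ccccc2)c(CCCCC)c1 | intermediate
17 | 4-[(2-heptyl-6-hydroxy-4-methoxybenzoyl)oxy]-2-methoxy-6-pentylbenzoic acid | CCCCCCCc1cc(OC)cc(O)c1C(=O)Oc1cc(CCCCC)c(C(=O)O)c(OC)c1 | target

Total step count: 9.
Longest linear sequence: 7 steps (7 → 8 → 9 → 12 → 13 → 15 → 16 → 17). The ring B branch contributes 2 steps before the union.

Steps most likely to fail

**Step 1.** The cascade may stall after the conjugate addition. Long heating with alkoxide and adventitious water may also hydrolyse and decarboxylate the β-keto ester, and the high-boiling alcohol may complicate isolation.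

The fallback sets out from 1 and comes back at 6. It moves the ring construction into the methyl ester series and exchanges the ester only after aromatization.
- Compound 1, dimethyl malonate and NaOMe in refluxing MeOH pass through the open-chain adduct dimethyl 2-(2-oxononan-4-yl)propanedioate F1. They should give methyl trans-2-hydroxy-4-oxo-6-pentylcyclohex-2-ene-1-carboxylate F2.
- Br2 in DMF (0 °C, then 80 °C) leads through methyl trans-3-bromo-2-hydroxy-4-oxo-6-pentylcyclohex-2-ene-1-carboxylate F3 to methyl 2,4-dihydroxy-6-pentylbenzoate F4.
- Aqueous KOH at reflux under N2, followed by cold acid, gives 2,4-dihydroxy-6-pentylbenzoic acid F5.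
- The carboxylate of F5 alone is alkylated with BnBr and KHCO3 in DMF at rt to give 6.

**Step 2.** The freshly formed, highly activated resorcinol may be brominated further on the ring. HBr or bromide may also dealkylate the benzyl ester, after which the acid decarboxylates.

The fallback sets out from 4 and comes back at 6. It avoids halogen altogether.
- TBSOTf (2.5 equiv) and Et3N in CH2Cl2 at 0 °C convert 4 into benzyl 2,4-bis[(tert-butyldimethylsilyl)oxy]-6-pentylcyclohexa-1,3-diene-1-carboxylate F6.
- DDQ in toluene at rt removes hydride from C6 of F6. The resulting cation is stabilised by both silyloxy groups, and loss of a proton from C5 gives benzyl 2,4-bis[(tert-butyldimethylsilyl)oxy]-6-pentylbenzoate F7.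
- Bu4NF buffered with AcOH in THF at 0 °C releases 6.

**Step 5.** The lithiated toluate may condense with ester that has not yet been deprotonated. The anion may also decay while the slow SN2 reaction with an unactivated primary bromide proceeds.

The fallback sets out from 9 and comes back at 13. It hydrolyses first, so that the nucleophile carries no electrophilic carbonyl.
- KOH in aqueous DMSO at 90 °C gives 2-(benzyloxy)-4-methoxy-6-methylbenzoic acid F8.
- LiN(iPr)2 (2.3 equiv) in THF, −78 → 0 °C, forms lithium 2-(benzyloxy)-6-(lithiomethyl)-4-methoxybenzoate F9.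
- F9 is alkylated at carbon with 10, and acidification delivers 13 in the same number of steps.

Further compounds
F1 | step 1 | dimethyl 2-(2-oxononan-4-yl)propanedioate (racemic) | CCCCC[C@H](CC(C)=O)C(C(=O)OC)C(=O)OC
F2 | step 1 | methyl trans-2-hydroxy-4-oxo-6-pentylcyclohex-2-ene-1-carboxylate (racemic) | CCCCC[C@@H]1CC(=O)C=C(O)[C@H]1C(=O)OC
F3 | step 1 | methyl trans-3-bromo-2-hydroxy-4-oxo-6-pentylcyclohex-2-ene-1-carboxylate (racemic) | CCCCC[C@@H]1CC(=O)C(Br)=C(O)[C@H]1C(=O)OC
F4 | step 1 | methyl 2,4-dihydroxy-6-pentylbenzoate | CCCCCc1cc(O)cc(O)c1C(=O)OC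
F5 | step 1 | 2,4-dihydroxy-6-pentylbenzoic acid | CCCCCc1cc(O)cc(O)c1C(=O)O
F6 | step 2 | benzyl 2,4-bis[(tert-butyldimethylsilyl)oxy]-6-pentylcyclohexa-1,3-diene-1-carboxylate (racemic) | CCCCC[C@@H]1CC(O[Si](C)(C)C(C)(C)C)=CC(O[Si](C)(C)C(C)(C)C)=C1C(=O)OCc1ccccc1
F7 | step 2 | benzyl 2,4-bis[(tert-butyldimethylsilyl)oxy]-6-pentylbenzoate | CCCCCc1cc(O[Si](C)(C)C(C)(C)C)cc(O[Si](C)(C)C(C)(C)C)c1C(=O)OCc1ccccc1
F8 | step 5 | 2-(benzyloxy)-4-methoxy-6-methylbenzoic acid | Cc1cc(OC)cc(OCc2ccccc2)c1C(=O)O
F9 | step 5 | lithium 2-(benzyloxy)-6-(lithiomethyl)-4-methoxybenzoate | [Li]Cc1cc(OC)cc(OCc2ccccc2)c1C(=O)O[Li]
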